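If you want to know whether exchange keeps up in this flask, follow one molecule to its fork: it either reacts or changes hand.

common to all: left-handed substrate 0.25 M; right-handed substrate 0.25 M

|  | reagent | precatalyst | remark | time |
|---|---|---|---|---|
| Tuesday's | 0.77 M | 0.50 mM | run made earlier |  |
| Sunday's | 1.2 M | 0.50 mM | run made earlier |  |
| Saturday's | 0.55 M | 0.25 mM | run made earlier |  |
| flask | 0.550 M | 0.50 mM |  | 2.0 h |

- Tuesday's (time / h: left-handed product / %, right-handed product / %): 0.333: 42, 23; 0.667: 59, 36; 1.00: 61, 37; 1.33: 61, 38; 1.50: 64, 41; 2.00: 64, 37; 2.50: 60, 41
- Sunday's (time / h: left-handed product / %, right-handed product / %): 0.333: 53, 36; 0.667: 62, 35; 1.00: 61, 36; 1.33: 61, 38; 1.50: 59, 41; 2.00: 59, 42; 2.50: 64, 36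
- Saturday's (time / h: left-handed product / %, right-handed product / %): 0.200: 15, 5; 0.667: 46, 28; 1.00: 52, 27; 1.50: 52, 31; 2.50: 64, 35

(each reading ± 2 percentage points)

- catalyst is single-handed; left-handed substrate and right-handed substrate are mirror images of each other, charged as a racemate, each of them at the stated concentration
- the analysis behind the earlier runs scatters by 2 percentage points, standard deviation
- an excess is the difference of the two amounts in percent of their sum
- an excess is below zero if the other one leads

1. left-handed product and right-handed product together, in percent of the left-handed substrate and right-handed substrate charged together, at 2.0 h
2. excess of left-handed product over right-handed product in the product at 2.0 h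
3. whether the exchange between left-handed substrate and right-handed substrate keeps pace with the reaction: how far the product's excess at 2.0 h gets from its value without exchange to its value with instant exchange (above 80% keeps pace, below 20% hardly takes part, else lags behind)

1. Here is the oddity. Left-handed substrate is half of the charge, yet Saturday's run reads 64% left-handed product at 2.50 h, beside 35% right-handed product.
2. So right-handed substrate must cross over: on that reading, at least 28.0% of it did so before reacting.
3. A molecule that changes hand many times before reacting forgets its origin. It then ends as left-handed product with one fixed chance, w, set by the selectivity factor.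
4. Saturday's is the slowest run, so I read w there. Its last readings give 64.4%.
5. The chance of left less the chance of right gives, as a reading, 28.7%: the ceiling excess, the product's excess with instant exchange.
6. This flask has c(reagent) 0.550 M, as on Saturday, with twice the precatalyst. It should run between Saturday's and Tuesday's.
7. Tuesday's late readings give an excess of 23.0%. Without exchange, the two substrates, charged equal, give equal product at full conversion, so near completion I take the share of the ceiling as the share of the way. Midway to the ceiling, I expect 25.9%, which is 90.2% of the ceiling, so I expect exchange to keep pace in this flask. I expect the total near Saturday's 99.0% at 2.50 h.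
8. The forecast gives 98.5%, 25% and keeps pace, its excess below mine: “The excess stays nearly flat with conversion, so exchange mostly keeps up.”

The flask gives 97.9% with excess 25.1%, and exchange keeps pace, 87% of the way.

    reagent + catalyst + left-handed substrate → catalyst + left-handed product (k = 14.0 /M²/s)
    reagent + catalyst + right-handed substrate → catalyst + right-handed product (k = 7.80 /M²/s)
    left-handed substrate ⇌ right-handed substrate (k = 0.00270 /s)
    precatalyst → catalyst (k = 8.70 × 10⁻⁴ /s)

At 2.00 h, right-handed substrate leads left-handed substrate in what is left of the two in the flask by an excess of 1.76%. The flask's product excess stands at 87.5% of the ceiling. The same flask with 2.2 M of reagent gives 100% and excess 17.7%, which is 61.7% of the ceiling.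

(The data come from a simulation for substances that don't exist; scatter was added.)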